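In the south run substrate reads 30.0% of the charge at 60.0 s, while product climbs from 2.1% at 25.0 s to 5.9% at 60.0 s; the north run, charged with 0.34 M, reads 2.0% of product at 60.0 s.

| flask | substrate | remark | time |
|---|---|---|---|
| north | 0.34 M | run made earlier |  |
| south | 0.91 M | run made earlier |  |
| alpha | 0.50 M |  | 2.0 min |
| theta | 0.60 M |  | 2.0 min |
| epsilon | 3.0 M |  | 2.0 min |
| zeta | 0.30 M |  | 2.0 min |
| delta | 1.0 M |  | 2.0 min |

| run | time / s | product / % | substrate / % |
|---|---|---|---|
| north | 12.0 | 0.4 | 57.8 |
| north | 25.0 | 1.0 | 40.4 |
| north | 40.0 | 2.0 | 34.0 |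
| north | 50.0 | 2.5 | 32.7 |
| north | 60.0 | 2.0 | 32.3 |
| south | 12.0 | 1.7 | 58.3 |
| south | 25.0 | 2.1 | 40.1 |
| south | 40.0 | 3.1 | 33.4 |
| south | 50.0 | 5.0 | 30.9 |
| south | 60.0 | 5.9 | 30.0 |

(standard deviation of a reading: 0.5 percentage points)

1. ranking by amount of product, in percent of the substrate charged, from high to low, at 2.0 min (alpha / theta / epsilon / zeta / delta)
2. the amount of product, in percent of the substrate charged of the flask you put first, at 2.0 min
3. the amount of product, in percent of the substrate charged of the flask you put last, at 2.0 min

- what was read earlier has a scatter of 0.5 percentage points, one standard deviation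

I read this as product breeding product (autocatalysis). With p the share of the charge turned to product and c(substrate) the charge, I take dp/dt = g·c(substrate)·p·(1−p). This integrates in closed form: ln[p/(1−p)] rises in a straight line, with time constant 1/(g·c(substrate)).

The two south readings give the growth constant g = 0.0337 L mol⁻¹ s⁻¹, a reading that carries their scatter. Since g·c(substrate) is larger in epsilon than in zeta, I rank the flasks by charge.

Epsilon has no reading of its own, so I assume it starts from the south odds at 60.0 s, 0.0627. Its rate is 0.101 s⁻¹, a time constant of 9.90 s, and by 2.00 min this gives 96.4%.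

The forecast gives epsilon > delta > theta > alpha > zeta, with 28% first and 3.9% last, on the ground that “the percent yield rises with concentration, so the ranking follows concentration”.

The flask gives epsilon > delta > theta > alpha > zeta, with 85.3% first and 5.72% last.

    substrate + product → 2 product (k = 0.0850 L mol⁻¹ s⁻¹)
    substrate → product (k = 6.60 × 10⁻⁴ s⁻¹)
    substrate ⇌ dormant form (K = 2.10, k = 0.0540 s⁻¹)

Between 1.00 min and 2.00 min the odds in epsilon rise at 0.0285 s⁻¹, slower than g·c(substrate). At 2.00 min epsilon still holds 13.4% as dormant form against 1.38% as substrate, a ratio of 9.71 where the equilibrium constant is 2.1. The neighbour of epsilon charged with 1.8 M gets the same reckoning: the south odds and a rate of 0.0607 s⁻¹ give 70.4%, and at 2.00 min that neighbour holds 64.4% of product.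

All runs stem from a simulated flask with constants of no real substance; noise was put on by code.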